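**Plan**

- Cuts, in retrosynthetic order: the aryl ether bond O1–C7a (O1 stays as the hydroxyl oxygen on C2); the two carbinol C–H bonds at C2 and at the side-chain CH(OH); then C2–C3 and the side-chain carbinol–methine bond (two Claisen acylations) and C3–C3a (Negishi coupling). This leaves rings A, B and C as simple benzoic and arylacetic acids.
- Enabling feature: O1–C2(ring A)–C3(CH2OH)–ring B and, on C5, HO–CH(ring B)–CH(CH2OH)–ring C are the same aryl–CH(O)–CH(aryl)–CH2OH unit with the same syn (S,R) configuration. Ring B is the methine aryl of the first unit and the carbinol aryl of the second.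
- Forward: the ring B acid chloride acylates the ring C acetate, an acetate arm is coupled to ring B at its iodide, the ring A acid chloride acylates that arm, and the flat bis(α-aryl β-keto ester) is reduced at both ketones in one operation. The dihydrofuran ring, the only ring formed, closes last by O-arylation.
- Stereochemistry: all four centers arise in the twofold asymmetric transfer hydrogenation with dynamic kinetic resolution (the (S,S) catalyst makes both carbinols S, and each labile methine is drawn syn to its carbinol). The ring closure does not break the C2–O bond, so the syn unit becomes the trans-(2S,3R) ring.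

Key step: step 12

Remark: locants are those of 2,3-dihydrobenzofuran (O1, C2, C3, C3a, C4 to C7, C7a); ring A is the aryl on C2, ring B the benzo ring, ring C the aryl of the C5 side chain. The (S,S)-TsDPEN complex is assumed to reduce both aryl ketones with the facial sense it shows for simple aryl alkyl ketones.

**Route**

Step 1
Reactants: 1 4-amino-3-methoxybenzoic acid
Product: 2 4-amino-3-iodo-5-methoxybenzoic acid
Conditions: ICl (1.05 equiv), AcOH, rt
Reagents that add atoms: iodine monochloride, ClI
Why: Electrophilic aromatic iodination, in which the amino group directs ICl to its only free ortho position (C5), a position that is also meta to the deactivating carboxyl group.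

Step 2
Reactants: 2 4-amino-3-iodo-5-methoxybenzoic acid
Product: 4 4-bromo-3-iodo-5-methoxybenzoic acid, via arenediazonium bromide 3 (not isolated)
Conditions: NaNO2, 48% HBr, H2O, 0 °C; then CuBr (0.3 equiv), 48% HBr, 0 → 60 °C
Reagents that add atoms: hydrogen bromide, Br (bromine of 4 and bromide of 3); sodium nitrite, [Na+].[O-]N=O (outer nitrogen of 3 only, lost again as dinitrogen)
Why: Sandmeyer bromination, in which diazotisation and copper-mediated radical replacement of the diazonium group put bromine on the future C7a without touching the C–I bond.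

Step 3
Reactants: 4 4-bromo-3-iodo-5-methoxybenzoic acid
Product: 5 4-bromo-3-iodo-5-methoxybenzoyl chloride
Conditions: (COCl)2, DMF (cat.), CH2Cl2, 0 °C → rt
Reagents that add atoms: oxalyl chloride, O=C(Cl)C(=O)Cl
Why: Acid chloride formation through the chloroiminium species from DMF and oxalyl chloride, which leaves the aryl halides and the methyl ether untouched.

Step 4
Reactants: 6 homovanillic acid (4-hydroxy-3-methoxyphenylacetic acid)
Product: 7 methyl 2-(4-hydroxy-3-methoxyphenyl)acetate
Conditions: MeOH, H2SO4 (cat.), reflux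
Reagents that add atoms: methanol, CO
Why: Fischer esterification of the aliphatic acid, under which the phenol does not react.

Step 5
Reactants: 7 methyl 2-(4-hydroxy-3-methoxyphenyl)acetate
Product: 8 methyl 2-(4-benzyloxy-3-methoxyphenyl)acetate
Conditions: BnBr, K2CO3, acetone, reflux
Reagents that add atoms: benzyl bromide, BrCc1ccccc1
Why: Williamson ether synthesis, in which K2CO3 ionises only the phenol, so the benzyl group goes on oxygen and the arylacetate CH2 stays intact.

Step 6
Reactants: 8 methyl 2-(4-benzyloxy-3-methoxyphenyl)acetate; 5 4-bromo-3-iodo-5-methoxybenzoyl chloride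
Product: 10 methyl 2-(4-benzyloxy-3-methoxyphenyl)-3-(4-bromo-3-iodo-5-methoxyphenyl)-3-oxopropanoate (both methine epimers and enol), via lithium ester enolate 9 (not isolated)
Conditions: LiN(SiMe3)2 (2.1 equiv), THF, −78 °C; then 5, −78 → 0 °C; aq NH4Cl
Reagents that add atoms: lithium bis(trimethylsilyl)amide, [Li+].C[Si](C)(C)[N-][Si](C)(C)C (lithium of 9 only; nothing remains in 10)
Why: Crossed Claisen condensation (C-acylation of an ester enolate by an acid chloride), in which the second equivalent of base stores the more acidic product as its enolate and so prevents double acylation, while the amide base does not exchange with aryl iodide or bromide at −78 °C.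

Step 7
Reactants: 11 methyl bromoacetate
Product: 12 bromo(2-methoxy-2-oxoethyl)zinc (Reformatsky reagent, kept as a titrated THF solution)
Conditions: Zn dust (activated with Me3SiCl and BrCH2CH2Br), THF, 25–35 °C
Reagents that add atoms: zinc, [Zn]
Why: Oxidative insertion of activated zinc into the C–Br bond gives the Reformatsky reagent, a carbon-bound zinc ester enolate that is stable enough in THF to be used as a stock solution.

Step 8
Reactants: 10 methyl 2-(4-benzyloxy-3-methoxyphenyl)-3-(4-bromo-3-iodo-5-methoxyphenyl)-3-oxopropanoate; 12 bromo(2-methoxy-2-oxoethyl)zinc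
Product: 13 methyl 2-(4-benzyloxy-3-methoxyphenyl)-3-[4-bromo-3-methoxy-5-(2-methoxy-2-oxoethyl)phenyl]-3-oxopropanoate
Conditions: 12 (3 equiv), Pd(dba)2 (3 mol %), P(t-Bu)3 (3 mol %), THF, 0 °C → rt, stopped when 10 is consumed
Reagents that add atoms: none
Why: Negishi coupling of a Reformatsky reagent (palladium-catalysed α-arylation of a zinc ester enolate), in which zerovalent palladium inserts into the C–I bond much faster than into the C–Br bond flanked by two ortho substituents, and the first equivalent of 12 converts the acidic keto ester into its zinc enolate, which also shields the ketone from Reformatsky addition.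

Step 9
Reactants: 14 vanillic acid (4-hydroxy-3-methoxybenzoic acid)
Product: 16 4-benzyloxy-3-methoxybenzoic acid, via benzyl 4-benzyloxy-3-methoxybenzoate 15 (not isolated)
Conditions: BnBr (2.3 equiv), K2CO3, DMF, 60 °C; then aq NaOH, MeOH, 70 °C; HCl
Reagents that add atoms: benzyl bromide, BrCc1ccccc1; sodium hydroxide, [Na+].[OH-] (one carboxyl oxygen of 16)
Why: Williamson benzylation of phenoxide and carboxylate followed by saponification of the benzyl ester in the same flask, which leaves the hydroxide-stable aryl benzyl ether.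

Step 10
Reactants: 16 4-benzyloxy-3-methoxybenzoic acid
Product: 17 4-benzyloxy-3-methoxybenzoyl chloride
Conditions: (COCl)2, DMF (cat.), CH2Cl2, 0 °C → rt
Reagents that add atoms: oxalyl chloride, O=C(Cl)C(=O)Cl
Why: Acid chloride formation under chloroiminium catalysis, mild enough to keep the benzyl ether.

Step 11
Reactants: 13 methyl 2-(4-benzyloxy-3-methoxyphenyl)-3-[4-bromo-3-methoxy-5-(2-methoxy-2-oxoethyl)phenyl]-3-oxopropanoate; 17 4-benzyloxy-3-methoxybenzoyl chloride
Product: 19 methyl 2-(4-benzyloxy-3-methoxyphenyl)-3-{3-[1-(4-benzyloxy-3-methoxyphenyl)-3-methoxy-1,3-dioxopropan-2-yl]-4-bromo-5-methoxyphenyl}-3-oxopropanoate (bis(α-aryl β-keto ester) with both methines labile), via dilithium dienolate 18 (not isolated)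
Conditions: LiN(SiMe3)2 (3.2 equiv), THF, −78 °C; then 17 (1.05 equiv), −78 → −20 °C; AcOH, aq NH4Cl
Reagents that add atoms: lithium bis(trimethylsilyl)amide, [Li+].C[Si](C)(C)[N-][Si](C)(C)C (lithium of 18 only; nothing remains in 19)
Why: Crossed Claisen condensation on a dianion, in which the unstabilised arylacetate enolate of 18 is by far the stronger carbon nucleophile and takes the acid chloride, the keto ester enolate stays a spectator, and the third equivalent of base stores the new keto ester as its enolate.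

Step 12
Reactants: 19 bis(α-aryl β-keto ester)
Product: 20 methyl (2S,3S)-2-(4-benzyloxy-3-methoxyphenyl)-3-{4-bromo-3-[(1S,2S)-1-(4-benzyloxy-3-methoxyphenyl)-1-hydroxy-3-methoxy-3-oxopropan-2-yl]-5-methoxyphenyl}-3-hydroxypropanoate (bis(syn β-hydroxy ester))
Conditions: RuCl[(S,S)-TsDPEN](p-cymene) (5 mol %), HCO2H/Et3N (5:2), DMF, 40 °C
Reagents that add atoms: none
Why: Proposed new method: formate turns the chloride complex into the 18-electron divalent ruthenium hydride, which hands its hydride and the proton of the ligand NH2 group to each ketone through an outer-sphere six-membered transition state, while Et3N keeps the two methines of 19 (each flanked by ketone, ester and aryl group) epimerising through their enols faster than either ketone is reduced. The closest known reaction type is the asymmetric transfer hydrogenation with dynamic kinetic resolution of α-substituted aryl β-keto esters and of 3-arylchroman-4-ones with the same catalyst family; new here are the acyclic α-aryl substrate and the presence of two such sites in one molecule. No ring closes in this step. Both carbinol centers are set by the catalyst: the aryl group conjugated with each carbonyl (ring A at one site, ring B at the other) lies under the p-cymene ligand (CH/π contact), which with the (S,S) ligand gives the (S) alcohol at both sites. Both methine centers are set by the substrate under that constraint: with no chelating metal the hydride should arrive anti to the large α-aryl group with the ester gauche to the carbonyl oxygen (Felkin–Anh), so that of the two interconverting epimers only the one leading to the syn hydroxy ester is reduced fast. The step needs one face at each of two ketones and the syn relationship at each of two labile methines; the first is secured by the aryl ketone at both sites, the second by the bulk of the α-aryl groups (ortho-bromo ring B and ring C) and the acidity of the methines, and as the two events are independent a wrong event should give a separable diastereomer and not the enantiomer.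

Step 13
Reactants: 20 bis(syn β-hydroxy ester)
Product: 21 (1S,2R)-1-(4-benzyloxy-3-methoxyphenyl)-2-{5-[(1S,2R)-2-(4-benzyloxy-3-methoxyphenyl)-1,3-dihydroxypropyl]-2-bromo-3-methoxyphenyl}propane-1,3-diol (tetraol)
Conditions: LiBH4 (5 equiv), THF/MeOH (20:1), 0 °C → rt
Reagents that add atoms: none
Why: Ester reduction with LiBH4, which reduces methyl esters but not aryl bromides or benzyl ethers and is too weakly basic to epimerise the α-aryl methines or start retro-aldol cleavage before hydride transfer (the descriptor of each methine changes from S to R only because CH2OH ranks below the carbinol carbon).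

Step 14
Reactants: 21 tetraol
Product: 22 (1S,2R)-1-(4-benzyloxy-3-methoxyphenyl)-2-{5-[(1S,2R)-2-(4-benzyloxy-3-methoxyphenyl)-1-hydroxy-3-(triisopropylsilyloxy)propyl]-2-bromo-3-methoxyphenyl}-3-(triisopropylsilyloxy)propan-1-ol
Conditions: TIPSCl (2.4 equiv), imidazole, DMF, 0 °C → rt
Reagents that add atoms: triisopropylsilyl chloride, CC(C)[Si](Cl)(C(C)C)C(C)C
Why: Silylation with a bulky chlorosilane takes the two primary alcohols and leaves the hindered secondary benzylic alcohols free, which removes the primary oxygen that could otherwise close a competing five-membered ring onto C7a and gives an ether that does not migrate under base.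

Step 15
Reactants: 22 bis(triisopropylsilyl) ether
Product: 23 (1S,2R)-2-(4-benzyloxy-3-methoxyphenyl)-1-[(2S,3R)-2-(4-benzyloxy-3-methoxyphenyl)-7-methoxy-3-(triisopropylsilyloxymethyl)-2,3-dihydrobenzofuran-5-yl]-3-(triisopropylsilyloxy)propan-1-ol
Conditions: CuI (20 mol %), 3,4,7,8-tetramethyl-1,10-phenanthroline (40 mol %), Cs2CO3 (2 equiv), toluene, 110 °C, argon
Reagents that add atoms: none
Why: Intramolecular Ullmann-type etherification on monovalent copper, in which the C2 alkoxide replaces bromide at C7a in a five-membered ring closure at the aryl carbon, the C2–O bond is never broken so the syn unit gives the trans-(2S,3R) ring with retention, and the second benzylic alcohol cannot reach the bromide.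

Step 16
Reactants: 23 protected trans-dihydrobenzofuran
Product: 24 (1S,2R)-2-(4-benzyloxy-3-methoxyphenyl)-1-[(2S,3R)-2-(4-benzyloxy-3-methoxyphenyl)-3-(hydroxymethyl)-7-methoxy-2,3-dihydrobenzofuran-5-yl]propane-1,3-diol
Conditions: Bu4NF, THF, 0 °C → rt
Reagents that add atoms: none
Why: Fluoride-induced cleavage of both Si–O bonds, driven by the strong Si–F bond, frees the primary alcohols without affecting benzyl ethers or the benzylic stereocenters.

Step 17
Reactants: 24 dibenzyl ether triol
Product: 25 (1S,2R)-2-(4-hydroxy-3-methoxyphenyl)-1-[(2S,3R)-2-(4-hydroxy-3-methoxyphenyl)-3-(hydroxymethyl)-7-methoxy-2,3-dihydrobenzofuran-5-yl]propane-1,3-diol (CNP0294468.1)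
Conditions: H2 (1 atm), 10% Pd/C, EtOAc/EtOH, rt, stopped after uptake of two equivalents
Reagents that add atoms: none
Why: Hydrogenolysis of the two aryl benzyl ethers on palladium under neutral conditions, where the benzylic C2–O1 bond and the benzylic alcohol, which are cleaved only under acidic or forcing conditions, should survive.

**Compound list**

1 | 4-amino-3-methoxybenzoic acid | COc1cc(C(=O)O)ccc1N | starting material
2 | 4-amino-3-iodo-5-methoxybenzoic acid | COc1cc(C(=O)O)cc(I)c1N | intermediate
3 | 4-carboxy-2-iodo-6-methoxybenzenediazonium bromide | COc1cc(C(=O)O)cc(I)c1[N+]#N.[Br-] | intermediate (not isolated)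
4 | 4-bromo-3-iodo-5-methoxybenzoic acid | COc1cc(C(=O)O)cc(I)c1Br | intermediate
5 | 4-bromo-3-iodo-5-methoxybenzoyl chloride | COc1cc(C(=O)Cl)cc(I)c1Br | intermediate
6 | homovanillic acid | COc1cc(CC(=O)O)ccc1O | starting material
7 | methyl 2-(4-hydroxy-3-methoxyphenyl)acetate | COC(=O)Cc1ccc(O)c(OC)c1 | intermediate
8 | methyl 2-(4-benzyloxy-3-methoxyphenyl)acetate | COC(=O)Cc1ccc(OCc2ccccc2)c(OC)c1 | intermediate
9 | lithium enolate of 8 | COC([O-])=Cc1ccc(OCc2ccccc2)c(OC)c1.[Li+] | intermediate (not isolated)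
10 | methyl 2-(4-benzyloxy-3-methoxyphenyl)-3-(4-bromo-3-iodo-5-methoxyphenyl)-3-oxopropanoate | COC(=O)C(C(=O)c1cc(I)c(Br)c(OC)c1)c1ccc(OCc2ccccc2)c(OC)c1 | intermediate
11 | methyl bromoacetate | COC(=O)CBr | starting material
12 | bromo(2-methoxy-2-oxoethyl)zinc | COC(=O)C[Zn]Br | intermediate
13 | methyl 2-(4-benzyloxy-3-methoxyphenyl)-3-[4-bromo-3-methoxy-5-(2-methoxy-2-oxoethyl)phenyl]-3-oxopropanoate | COC(=O)Cc1cc(C(=O)C(C(=O)OC)c2ccc(OCc3ccccc3)c(OC)c2)cc(OC)c1Br | intermediate
14 | vanillic acid | COc1cc(C(=O)O)ccc1O | starting material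
15 | benzyl 4-benzyloxy-3-methoxybenzoate | COc1cc(C(=O)OCc2ccccc2)ccc1OCc1ccccc1 | intermediate (not isolated)
16 | 4-benzyloxy-3-methoxybenzoic acid | COc1cc(C(=O)O)ccc1OCc1ccccc1 | intermediate
17 | 4-benzyloxy-3-methoxybenzoyl chloride | COc1cc(C(=O)Cl)ccc1OCc1ccccc1 | intermediate
18 | dilithium dienolate of 13 | COC([O-])=Cc1cc(C([O-])=C(C(=O)OC)c2ccc(OCc3ccccc3)c(OC)c2)cc(OC)c1Br.[Li+].[Li+] | intermediate (not isolated)
19 | methyl 2-(4-benzyloxy-3-methoxyphenyl)-3-{3-[1-(4-benzyloxy-3-methoxyphenyl)-3-methoxy-1,3-dioxopropan-2-yl]-4-bromo-5-methoxyphenyl}-3-oxopropanoate | COc1cc(C(=O)C(C(=O)OC)c2cc(C(=O)C(C(=O)OC)c3ccc(OCc4ccccc4)c(OC)c3)cc(OC)c2Br)ccc1OCc1ccccc1 | intermediate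
20 | methyl (2S,3S)-2-(4-benzyloxy-3-methoxyphenyl)-3-{4-bromo-3-[(1S,2S)-1-(4-benzyloxy-3-methoxyphenyl)-1-hydroxy-3-methoxy-3-oxopropan-2-yl]-5-methoxyphenyl}-3-hydroxypropanoate | COc1cc([C@@H](O)[C@@H](C(=O)OC)c2cc([C@@H](O)[C@@H](C(=O)OC)c3ccc(OCc4ccccc4)c(OC)c3)cc(OC)c2Br)ccc1OCc1ccccc1 | intermediate
21 | (1S,2R)-1-(4-benzyloxy-3-methoxyphenyl)-2-{5-[(1S,2R)-2-(4-benzyloxy-3-methoxyphenyl)-1,3-dihydroxypropyl]-2-bromo-3-methoxyphenyl}propane-1,3-diol | COc1cc([C@@H](O)[C@@H](CO)c2cc([C@@H](O)[C@@H](CO)c3ccc(OCc4ccccc4)c(OC)c3)cc(OC)c2Br)ccc1OCc1ccccc1 | intermediate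
22 | (1S,2R)-1-(4-benzyloxy-3-methoxyphenyl)-2-{5-[(1S,2R)-2-(4-benzyloxy-3-methoxyphenyl)-1-hydroxy-3-(triisopropylsilyloxy)propyl]-2-bromo-3-methoxyphenyl}-3-(triisopropylsilyloxy)propan-1-ol | COc1cc([C@@H](O)[C@@H](CO[Si](C(C)C)(C(C)C)C(C)C)c2cc([C@@H](O)[C@@H](CO[Si](C(C)C)(C(C)C)C(C)C)c3ccc(OCc4ccccc4)c(OC)c3)cc(OC)c2Br)ccc1OCc1ccccc1 | intermediate
23 | (1S,2R)-2-(4-benzyloxy-3-methoxyphenyl)-1-[(2S,3R)-2-(4-benzyloxy-3-methoxyphenyl)-7-methoxy-3-(triisopropylsilyloxymethyl)-2,3-dihydrobenzofuran-5-yl]-3-(triisopropylsilyloxy)propan-1-ol | COc1cc([C@H]2Oc3c(OC)cc([C@@H](O)[C@@H](CO[Si](C(C)C)(C(C)C)C(C)C)c4ccc(OCc5ccccc5)c(OC)c4)cc3[C@@H]2CO[Si](C(C)C)(C(C)C)C(C)C)ccc1OCc1ccccc1 | intermediate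
24 | (1S,2R)-2-(4-benzyloxy-3-methoxyphenyl)-1-[(2S,3R)-2-(4-benzyloxy-3-methoxyphenyl)-3-(hydroxymethyl)-7-methoxy-2,3-dihydrobenzofuran-5-yl]propane-1,3-diol | COc1cc([C@H]2Oc3c(OC)cc([C@@H](O)[C@@H](CO)c4ccc(OCc5ccccc5)c(OC)c4)cc3[C@@H]2CO)ccc1OCc1ccccc1 | intermediate
25 | (1S,2R)-2-(4-hydroxy-3-methoxyphenyl)-1-[(2S,3R)-2-(4-hydroxy-3-methoxyphenyl)-3-(hydroxymethyl)-7-methoxy-2,3-dihydrobenzofuran-5-yl]propane-1,3-diol | COc1cc([C@H]2Oc3c(OC)cc([C@@H](O)[C@@H](CO)c4ccc(O)c(OC)c4)cc3[C@@H]2CO)ccc1O | target

**Count**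

Total: 17 steps (the preparation of zinc reagent 12 included).
Longest linear sequence: 12 steps (1 → 2 → 4 → 5 → 10 → 13 → 19 → 20 → 21 → 22 → 23 → 24 → 25).

**Steps most likely to fail**

1. Step 12 (the proposed method). The process at risk is hydride delivery through the other methine epimer at one or both sites (ester instead of α-aryl group anti to the hydride), which would give anti units. A second risk is epimerisation of the hindered ortho-bromoaryl methine that is too slow to feed the fast-reacting epimer.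

   The fallback uses known chemistry, two consecutive Evans syn aldol reactions. It sets out from 8 (with 5 and 12 as partners) and returns to the route at tetraol 21.
   - Ester 8 is saponified (LiOH, THF/H2O) to 2-(4-benzyloxy-3-methoxyphenyl)acetic acid F1. This is coupled with (S)-4-benzyloxazolidin-2-one (DCC, DMAP, CH2Cl2) to the arylacetyl imide (S)-4-benzyl-3-[2-(4-benzyloxy-3-methoxyphenyl)acetyl]oxazolidin-2-one F2.
   - Acid chloride 5 is reduced with LiAlH(O-t-Bu)3 (THF, −78 °C) to 4-bromo-3-iodo-5-methoxybenzaldehyde F3.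
   - The Z boron enolate of F2 (Bu2BOTf, i-Pr2NEt, CH2Cl2, −78 → 0 °C) adds to F3 through the chair transition state governed by the auxiliary. This should give the (2S,3S) syn aldol imide F4, which carries the open-chain unit in its final configuration.
   - LiBH4 (THF, MeOH) removes the auxiliary and gives the (1S,2R) iodo diol F5. TBSOTf and 2,6-lutidine convert it into the bis(tert-butyldimethylsilyl) ether F6.
   - F6, which has no acidic proton, is coupled with zinc reagent 12 under the conditions of step 8 to the methyl arylacetate F7. LiOH gives the arylacetic acid F8, and DCC/DMAP with the same oxazolidinone gives the second imide F9.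
   - A second boron aldol reaction of F9 with commercial 4-benzyloxy-3-methoxybenzaldehyde should give the (2S,3S) syn aldol imide F10. LiBH4 then gives the bis-silylated diol F11, and Bu4NF removes both silyl groups to give 21.

2. Step 11. The process at risk is acylation at the oxygen of the stabilised keto ester enolate, or proton transfer from newly formed product to unreacted arylacetate enolate, in place of clean C-acylation.

   The fallback is aldol addition followed by oxidation. It sets out from 13 and returns at 19. Dienolate 18, made from 13 as in step 11 with 2.1 equivalents of base, is treated at −78 °C with commercial 4-benzyloxy-3-methoxybenzaldehyde. An aldehyde cannot acylate oxygen, and the stabilised enolate adds only reversibly. The resulting β-hydroxy ester, the aldol adduct F12 (diastereomer mixture, no consequence), is oxidised with Dess–Martin periodinane (NaHCO3, CH2Cl2) to 19.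

3. Step 8. The process at risk is loss of halide selectivity (oxidative addition into the C–Br bond under the electron-rich phosphine) or stalling of the catalyst by the zinc enolate of the keto ester.

   The fallback is a Stille allylation followed by oxidative cleavage. It sets out from 10 and returns at 13.
   - Allyltributylstannane and Pd(PPh3)4 (toluene, 100 °C) couple at the iodide only, since triphenylphosphine-ligated zerovalent palladium does not insert into the hindered bromide. This gives the allylarene methyl 3-(3-allyl-4-bromo-5-methoxyphenyl)-2-(4-benzyloxy-3-methoxyphenyl)-3-oxopropanoate F13.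
   - Lemieux–Johnson cleavage (OsO4 cat., NaIO4, 2,6-lutidine, dioxane/H2O) gives the arylacetaldehyde F14.
   - Pinnick oxidation (NaClO2, NaH2PO4, 2-methyl-2-butene, t-BuOH/H2O) gives the arylacetic acid F15.
   - Me3SiCHN2 (MeOH/toluene) methylates the acid to give 13.

Further compounds
F1 | step 12 | 2-(4-benzyloxy-3-methoxyphenyl)acetic acid | COc1cc(CC(=O)O)ccc1OCc1ccccc1
F2 | step 12 | (S)-4-benzyl-3-[2-(4-benzyloxy-3-methoxyphenyl)acetyl]oxazolidin-2-one | COc1cc(CC(=O)N(C(=O)OC2)[C@H]2Cc2ccccc2)ccc1OCc1ccccc1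
F3 | step 12 | 4-bromo-3-iodo-5-methoxybenzaldehyde | COc1cc(C=O)cc(I)c1Br
F4 | step 12 | (S)-4-benzyl-3-[(2S,3S)-2-(4-benzyloxy-3-methoxyphenyl)-3-(4-bromo-3-iodo-5-methoxyphenyl)-3-hydroxypropanoyl]oxazolidin-2-one | COc1cc([C@@H](O)[C@@H](C(=O)N(C(=O)OC2)[C@H]2Cc2ccccc2)c2ccc(OCc3ccccc3)c(OC)c2)cc(I)c1Br
F5 | step 12 | (1S,2R)-2-(4-benzyloxy-3-methoxyphenyl)-1-(4-bromo-3-iodo-5-methoxyphenyl)propane-1,3-diol | COc1cc([C@@H](O)[C@@H](CO)c2ccc(OCc3ccccc3)c(OC)c2)cc(I)c1Br
F6 | step 12 | (1S,2R)-2-(4-benzyloxy-3-methoxyphenyl)-1-(4-bromo-3-iodo-5-methoxyphenyl)-1,3-bis(tert-butyldimethylsilyloxy)propane | COc1cc([C@@H](O[Si](C)(C)C(C)(C)C)[C@@H](CO[Si](C)(C)C(C)(C)C)c2ccc(OCc3ccccc3)c(OC)c2)cc(I)c1Br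
F7 | step 12 | methyl 2-{5-[(1S,2R)-2-(4-benzyloxy-3-methoxyphenyl)-1,3-bis(tert-butyldimethylsilyloxy)propyl]-2-bromo-3-methoxyphenyl}acetate | COC(=O)Cc1cc([C@@H](O[Si](C)(C)C(C)(C)C)[C@@H](CO[Si](C)(C)C(C)(C)C)c2ccc(OCc3ccccc3)c(OC)c2)cc(OC)c1Br
F8 | step 12 | 2-{5-[(1S,2R)-2-(4-benzyloxy-3-methoxyphenyl)-1,3-bis(tert-butyldimethylsilyloxy)propyl]-2-bromo-3-methoxyphenyl}acetic acid | OC(=O)Cc1cc([C@@H](O[Si](C)(C)C(C)(C)C)[C@@H](CO[Si](C)(C)C(C)(C)C)c2ccc(OCc3ccccc3)c(OC)c2)cc(OC)c1Br
F9 | step 12 | (S)-4-benzyl-3-(2-{5-[(1S,2R)-2-(4-benzyloxy-3-methoxyphenyl)-1,3-bis(tert-butyldimethylsilyloxy)propyl]-2-bromo-3-methoxyphenyl}acetyl)oxazolidin-2-one | COc1cc([C@@H](O[Si](C)(C)C(C)(C)C)[C@@H](CO[Si](C)(C)C(C)(C)C)c2ccc(OCc3ccccc3)c(OC)c2)cc(CC(=O)N(C(=O)OC2)[C@H]2Cc2ccccc2)c1Br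
F10 | step 12 | (S)-4-benzyl-3-[(2S,3S)-3-(4-benzyloxy-3-methoxyphenyl)-2-{5-[(1S,2R)-2-(4-benzyloxy-3-methoxyphenyl)-1,3-bis(tert-butyldimethylsilyloxy)propyl]-2-bromo-3-methoxyphenyl}-3-hydroxypropanoyl]oxazolidin-2-one | COc1cc([C@@H](O)[C@@H](C(=O)N(C(=O)OC2)[C@H]2Cc2ccccc2)c2cc([C@@H](O[Si](C)(C)C(C)(C)C)[C@@H](CO[Si](C)(C)C(C)(C)C)c3ccc(OCc4ccccc4)c(OC)c3)cc(OC)c2Br)ccc1OCc1ccccc1
F11 | step 12 | (1S,2R)-1-(4-benzyloxy-3-methoxyphenyl)-2-{5-[(1S,2R)-2-(4-benzyloxy-3-methoxyphenyl)-1,3-bis(tert-butyldimethylsilyloxy)propyl]-2-bromo-3-methoxyphenyl}propane-1,3-diol | COc1cc([C@@H](O)[C@@H](CO)c2cc([C@@H](O[Si](C)(C)C(C)(C)C)[C@@H](CO[Si](C)(C)C(C)(C)C)c3ccc(OCc4ccccc4)c(OC)c3)cc(OC)c2Br)ccc1OCc1ccccc1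
F12 | step 11 | methyl 3-(4-benzyloxy-3-methoxyphenyl)-2-{5-[2-(4-benzyloxy-3-methoxyphenyl)-3-methoxy-3-oxopropanoyl]-2-bromo-3-methoxyphenyl}-3-hydroxypropanoate (diastereomer mixture) | COc1cc(C(O)C(C(=O)OC)c2cc(C(=O)C(C(=O)OC)c3ccc(OCc4ccccc4)c(OC)c3)cc(OC)c2Br)ccc1OCc1ccccc1
F13 | step 8 | methyl 3-(3-allyl-4-bromo-5-methoxyphenyl)-2-(4-benzyloxy-3-methoxyphenyl)-3-oxopropanoate | COC(=O)C(C(=O)c1cc(CC=C)c(Br)c(OC)c1)c1ccc(OCc2ccccc2)c(OC)c1
F14 | step 8 | methyl 2-(4-benzyloxy-3-methoxyphenyl)-3-[4-bromo-3-methoxy-5-(2-oxoethyl)phenyl]-3-oxopropanoate | COC(=O)C(C(=O)c1cc(CC=O)c(Br)c(OC)c1)c1ccc(OCc2ccccc2)c(OC)c1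
F15 | step 8 | 2-{2-bromo-5-[2-(4-benzyloxy-3-methoxyphenyl)-3-methoxy-3-oxopropanoyl]-3-methoxyphenyl}acetic acid | COC(=O)C(C(=O)c1cc(CC(=O)O)c(Br)c(OC)c1)c1ccc(OCc2ccccc2)c(OC)c1
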